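**Retrosynthetic overview**

- The target is (2R)-5,7-dimethoxy-8-prenylflavanone. The C2–phenyl bond is cut first, by asymmetric 1,4-arylation of a chromone, so ring C is handled at the chromone oxidation level.
- Ring C is opened at O1–C2 to an ortho-hydroxyaryl ethynyl ketone. Its phenol is traced back, by a retro-Claisen step, to the 1,1-dimethylallyl ether of the same oxygen. All three events run forward in one flask from an achiral ynone that has no ring C, no C-prenyl group and no phenyl ring.
- Enabling feature: O1 sits on C8a, which is ortho both to the prenylated C8 and to C4a carrying the C4 carbonyl. The ring oxygen can therefore first carry the C5 unit and hand it to C8 by a [3,3] shift, and is then placed to add to the alkyne terminus (future C2) that the C4 carbonyl activates.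
- The ynone comes from commercial 2-hydroxy-4,6-dimethoxybenzaldehyde by O-(1,1-dimethylpropargyl)ation, semihydrogenation, ethynyl addition and oxidation.
- Ring order: ring A (commercial arene) and ring B (phenylboronic acid) are bought; ring C is the only ring formed and is closed last.

Key step: step 5

Remark on the chemistry (assumption): the target is read as the 2R enantiomer; the sense of induction in stage (c) of step 5 is assigned by analogy with the cyclic-enone model for atropisomeric bisphosphines, in which the (R)-ligand delivers the aryl group to the face that corresponds to 2R here, and the (S)-ligand is used instead, with no other change, should the first run show the opposite sense; (R)-MeO-F12-BIPHEP stands for (R)-6,6'-dimethoxy-2,2'-bis[bis(3,4,5-trifluorophenyl)phosphino]-1,1'-biphenyl and cod for cycloocta-1,5-diene.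

**Route**

Step 1
Reactants: 1 2-hydroxy-4,6-dimethoxybenzaldehyde; 2 3-chloro-3-methylbut-1-yne
Product: 3 4,6-dimethoxy-2-[(2-methylbut-3-yn-2-yl)oxy]benzaldehyde
Conditions: 2 (1.3 equiv), CuCl2·2H2O (1 mol %), DBU (1.5 equiv), MeCN, 0 °C
Reagents that add atoms: none
Why: Copper-catalysed propargylic etherification, in which the tertiary propargylic chloride is ionised through a copper acetylide and captured at the tertiary carbon by the phenoxide that DBU frees from its hydrogen bond to the aldehyde; no stereocentre is formed.

Step 2
Reactants: 3 4,6-dimethoxy-2-[(2-methylbut-3-yn-2-yl)oxy]benzaldehyde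
Product: 4 4,6-dimethoxy-2-[(2-methylbut-3-en-2-yl)oxy]benzaldehyde
Conditions: H2 (1 atm), Pd/CaCO3 poisoned with Pb(OAc)2 (Lindlar catalyst), quinoline, EtOAc, 20 °C
Reagents that add atoms: none
Why: Lindlar semihydrogenation of a terminal alkyne should stop at the alkene on the poisoned palladium surface and leave the aldehyde and the aryl ether untouched, and at 20 °C the tertiary allyl aryl ether should not yet rearrange.

Step 3
Reactants: 4 4,6-dimethoxy-2-[(2-methylbut-3-en-2-yl)oxy]benzaldehyde; 5 ethynylmagnesium bromide
Product: 6 rac-1-{4,6-dimethoxy-2-[(2-methylbut-3-en-2-yl)oxy]phenyl}prop-2-yn-1-ol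
Conditions: 5 (0.5 M in THF, 1.5 equiv), THF, −20 to 0 °C; then aqueous work-up
Reagents that add atoms: none
Why: Grignard 1,2-addition to a non-enolisable aldehyde; the carbinol centre is formed as a racemate and is erased in step 4.

Step 4
Reactants: 6 rac-1-{4,6-dimethoxy-2-[(2-methylbut-3-en-2-yl)oxy]phenyl}prop-2-yn-1-ol
Product: 7 1-{4,6-dimethoxy-2-[(2-methylbut-3-en-2-yl)oxy]phenyl}prop-2-yn-1-one
Conditions: MnO2 (activated, 15 equiv), CH2Cl2, 20 °C
Reagents that add atoms: none
Why: Manganese dioxide oxidation of a benzylic-propargylic alcohol under neutral heterogeneous conditions should spare the acid- and heat-sensitive tertiary allyl aryl ether, the alkene and the electron-rich ring.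

Step 5
Reactants: 7 1-{4,6-dimethoxy-2-[(2-methylbut-3-en-2-yl)oxy]phenyl}prop-2-yn-1-one; 8 phenylboronic acid
Product: 11 (2R)-5,7-dimethoxy-8-(3-methylbut-2-en-1-yl)-2-phenyl-2,3-dihydro-4H-chromen-4-one, via phenol ynone 9 (not isolated), via chromone 10 (not isolated)
Conditions: (a) toluene (degassed), 100 °C; (b) Et3N (10 mol %), 60 °C; (c) [Rh(OH)(cod)]2 (1.5 mol %), (R)-MeO-F12-BIPHEP (3.3 mol %), 8 (3 equiv), H2O (10 equiv), 30 °C; one flask, argon
Reagents that add atoms: none
Why: Heating triggers an aromatic Claisen [3,3] shift of the 1,1-dimethylallyl ether to the only unsubstituted ortho carbon (with allylic transposition, so that the linear prenyl group arrives on the future C8) and tautomerisation to phenol 9, whose oxygen adds to the terminal alkyne carbon of the ynone to give chromone 10; phenylrhodium formed by transmetalation from 8 then inserts the C2=C3 bond and hydrolysis of the rhodium enolate releases 11. The closest known reaction types are tandem aromatic Claisen rearrangement/6-endo cyclisation sequences that give 8-allylated chromones, the amine-promoted cycloisomerisation of ortho-hydroxyaryl ynones and the rhodium-catalysed asymmetric 1,4-addition of arylboronic acids to chromones with electron-poor atropisomeric bisphosphines. Ring C is closed by a 6-endo-dig oxa-Michael addition that forms the O1–C2 bond at the chromone oxidation level, so the hot part of the sequence creates no stereocentre that could be scrambled. The only stereocentre, C2, is set in stage (c) by enantioface-selective carborhodation of 10 under control of the (R)-configured bisphosphine on rhodium, and the addition of phenyl and hydrogen across C2=C3 returns ring C to the flavanone oxidation level. The step needs regioselectivity in the sigmatropic shift (secured by the acyl group that blocks the second ortho carbon), 6-endo over 5-exo closure (secured by the unsubstituted β-carbon of the terminal ynone, its most electrophilic site) and chemoselectivity of phenylrhodium for the enone over the isolated trisubstituted prenyl alkene and the aryl ketone (secured by adding catalyst and boronic acid only when no ynone is left). No hydroxide or alkoxide base is added and stage (c) runs near room temperature, which should guard 11 against retro-oxa-Michael ring opening, the one path by which C2 could racemise.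

**Compound list**

1 | 2-hydroxy-4,6-dimethoxybenzaldehyde | COc1cc(O)c(C=O)c(OC)c1 | starting material
2 | 3-chloro-3-methylbut-1-yne | CC(C)(Cl)C#C | starting material
3 | 4,6-dimethoxy-2-[(2-methylbut-3-yn-2-yl)oxy]benzaldehyde | COc1cc(OC)c(C=O)c(OC(C)(C)C#C)c1 | intermediate
4 | 4,6-dimethoxy-2-[(2-methylbut-3-en-2-yl)oxy]benzaldehyde | COc1cc(OC)c(C=O)c(OC(C)(C)C=C)c1 | intermediate
5 | ethynylmagnesium bromide | C#C[Mg]Br | starting material
6 | rac-1-{4,6-dimethoxy-2-[(2-methylbut-3-en-2-yl)oxy]phenyl}prop-2-yn-1-ol (racemic) | COc1cc(OC)c(C(O)C#C)c(OC(C)(C)C=C)c1 | intermediate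
7 | 1-{4,6-dimethoxy-2-[(2-methylbut-3-en-2-yl)oxy]phenyl}prop-2-yn-1-one | COc1cc(OC)c(C(=O)C#C)c(OC(C)(C)C=C)c1 | intermediate
8 | phenylboronic acid | OB(O)c1ccccc1 | starting material
9 | 1-[2-hydroxy-4,6-dimethoxy-3-(3-methylbut-2-en-1-yl)phenyl]prop-2-yn-1-one (phenol ynone, not isolated) | COc1cc(OC)c(C(=O)C#C)c(O)c1CC=C(C)C | intermediate
10 | 5,7-dimethoxy-8-(3-methylbut-2-en-1-yl)-4H-chromen-4-one (chromone, not isolated) | COc1cc(OC)c2c(c1CC=C(C)C)OC=CC2=O | intermediate
11 | (2R)-5,7-dimethoxy-8-(3-methylbut-2-en-1-yl)-2-phenyl-2,3-dihydro-4H-chromen-4-one | COc1cc(OC)c2c(c1CC=C(C)C)O[C@@H](c1ccccc1)CC2=O | target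

**Step count and risks**

Total step count: 5. Longest linear sequence: 5 steps (from compound 1).

Steps most likely to fail:

1. Step 5. The terminal ynone may oligomerise, or the tertiary allyl group may be lost as isoprene, in competition with the [3,3] shift during the thermal stage. Carborhodation of the electron-rich chromone in the unpurified solution may also be slow or poorly face-selective, and reversible ring opening may erode the enantiomeric purity. The fallback moves the stereo-defining event into an organocatalytic ring closure; it sets out from 4 and comes back at 11. Compound 4 is heated in toluene at 100 °C, where the same Claisen shift should give 2-hydroxy-4,6-dimethoxy-3-(3-methylbut-2-en-1-yl)benzaldehyde F1. The lithium enolate of tert-butyl acetate (lithium diisopropylamide, THF, −78 °C, 2.5 equiv) is added to the aldehyde to give racemic tert-butyl 3-hydroxy-3-[2-hydroxy-4,6-dimethoxy-3-(3-methylbut-2-en-1-yl)phenyl]propanoate F2, which MnO2 should oxidise to tert-butyl 3-[2-hydroxy-4,6-dimethoxy-3-(3-methylbut-2-en-1-yl)phenyl]-3-oxopropanoate F3. Knoevenagel condensation with benzaldehyde (piperidine, AcOH, toluene, 20 °C) gives tert-butyl 2-[2-hydroxy-4,6-dimethoxy-3-(3-methylbut-2-en-1-yl)benzoyl]-3-phenylprop-2-enoate F4. A cinchona-alkaloid-derived bifunctional thiourea (10 mol %, toluene, −25 °C; the pseudoenantiomer that gives the 2R series) then closes ring C by enantioselective 6-endo-trig oxa-Michael addition to tert-butyl (2R)-5,7-dimethoxy-8-(3-methylbut-2-en-1-yl)-4-oxo-2-phenylchromane-3-carboxylate F5. TsOH at 80 °C in the same flask removes the activating ester by loss of 2-methylpropene and carbon dioxide to give 11.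

2. Step 1. O-Alkylation of the hydrogen-bonded, ortho-substituted phenoxide may be slow, so that elimination of HCl from the propargylic chloride takes over. The fallback replaces propargylation and semihydrogenation by a direct allylic etherification; it sets out from 1 and comes back at 4, by-passing 3. 2-Methylbut-3-en-2-ol is converted (n-BuLi, then di-tert-butyl dicarbonate, THF) into tert-butyl 2-methylbut-3-en-2-yl carbonate F6. Compound 1 is then O-allylated with F6 under Pd(PPh3)4 catalysis (5 mol %, THF, 0 °C). Ionisation by zerovalent palladium and attack of the phenoxide at the more substituted allyl terminus (decarboxylative Tsuji–Trost etherification) should give 4.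

3. Step 4. The unhindered terminal ynone may undergo conjugate addition and oligomerisation on the oxidant surface or on concentration. The fallback carries the alkyne in C-silylated form; it sets out from 4 and comes back at 10. Lithium (trimethylsilyl)acetylide (THF, −78 °C) is added to 4 to give rac-1-{4,6-dimethoxy-2-[(2-methylbut-3-en-2-yl)oxy]phenyl}-3-(trimethylsilyl)prop-2-yn-1-ol F7, and MnO2 should give the shielded ynone 1-{4,6-dimethoxy-2-[(2-methylbut-3-en-2-yl)oxy]phenyl}-3-(trimethylsilyl)prop-2-yn-1-one F8. Heating in toluene at 100 °C effects the Claisen shift to 1-[2-hydroxy-4,6-dimethoxy-3-(3-methylbut-2-en-1-yl)phenyl]-3-(trimethylsilyl)prop-2-yn-1-one F9. K2CO3 in MeOH at 20 °C then removes the silyl group and closes ring C to 10, which is arylated under the conditions of stage (c) of step 5 run as a separate operation.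

**Further compounds**

F1 | step 5 | 2-hydroxy-4,6-dimethoxy-3-(3-methylbut-2-en-1-yl)benzaldehyde | COc1cc(OC)c(C=O)c(O)c1CC=C(C)C
F2 | step 5 | rac-tert-butyl 3-hydroxy-3-[2-hydroxy-4,6-dimethoxy-3-(3-methylbut-2-en-1-yl)phenyl]propanoate | COc1cc(OC)c(C(O)CC(=O)OC(C)(C)C)c(O)c1CC=C(C)C
F3 | step 5 | tert-butyl 3-[2-hydroxy-4,6-dimethoxy-3-(3-methylbut-2-en-1-yl)phenyl]-3-oxopropanoate | COc1cc(OC)c(C(=O)CC(=O)OC(C)(C)C)c(O)c1CC=C(C)C
F4 | step 5 | tert-butyl 2-[2-hydroxy-4,6-dimethoxy-3-(3-methylbut-2-en-1-yl)benzoyl]-3-phenylprop-2-enoate | COc1cc(OC)c(C(=O)C(=Cc2ccccc2)C(=O)OC(C)(C)C)c(O)c1CC=C(C)C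
F5 | step 5 | tert-butyl (2R)-5,7-dimethoxy-8-(3-methylbut-2-en-1-yl)-4-oxo-2-phenylchromane-3-carboxylate (C3 epimers) | COc1cc(OC)c2c(c1CC=C(C)C)O[C@@H](c1ccccc1)C(C(=O)OC(C)(C)C)C2=O
F6 | step 1 | tert-butyl 2-methylbut-3-en-2-yl carbonate | CC(C)(C=C)OC(=O)OC(C)(C)C
F7 | step 4 | rac-1-{4,6-dimethoxy-2-[(2-methylbut-3-en-2-yl)oxy]phenyl}-3-(trimethylsilyl)prop-2-yn-1-ol | COc1cc(OC)c(C(O)C#C[Si](C)(C)C)c(OC(C)(C)C=C)c1
F8 | step 4 | 1-{4,6-dimethoxy-2-[(2-methylbut-3-en-2-yl)oxy]phenyl}-3-(trimethylsilyl)prop-2-yn-1-one | COc1cc(OC)c(C(=O)C#C[Si](C)(C)C)c(OC(C)(C)C=C)c1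
F9 | step 4 | 1-[2-hydroxy-4,6-dimethoxy-3-(3-methylbut-2-en-1-yl)phenyl]-3-(trimethylsilyl)prop-2-yn-1-one | COc1cc(OC)c(C(=O)C#C[Si](C)(C)C)c(O)c1CC=C(C)C
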